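## The problem

The target 9 is (−)-epicatechin-(4β→8)-4β-carboxymethyl-(−)-epicatechin. It consists of two (2R,3R)-2,3-cis-flavan-3-ol nuclei (upper unit: benzo ring A, pyran ring C, catechol ring B; lower unit: rings D, F and E in the same order) joined from C4 of ring C to C8 of ring D, with a CH2CO2H group on C4 of ring F. Of the six stereocentres, C2 and C3 of each unit are those of commercial (−)-epicatechin 1. The two C4 centres (4R in ring C, 4S in ring F, both substituents β and trans to the neighbouring C3 hydroxyl) must be created, and each can be controlled by its own C2 aryl group and C3 hydroxyl, which both lie on the α face. The interflavan bond brings two selectivity problems: C8 must react and not C6, and the union must stop at two units, although every flavan unit is both an arene nucleophile (C8) and the precursor of a C4 electrophile. The free compound is fragile (air oxidation of the catechol and phloroglucinol rings, epimerisation of C2 in base, acid cleavage of the interflavan bond), so the ten hydroxyls and the acid must be unmasked last under neutral conditions. The feature the plan uses is that rings A/C and rings D/F are the same nucleus, in which C4–H of the pyran ring is a hydride donor (the cation is para to O7 and ortho to O5 and O1) and C8–H of the benzo ring is the most nucleophilic arene position. One protected monomer can therefore supply both partners of the C4(ring C)–C8(ring D) bond, and C4 of ring F stays a CH2 group to which the acetate is attached afterwards; the target is then a two-unit procyanidin chain terminated by an acetate enolate equivalent.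

## Retrosynthesis

**9 ⇒ 8.** Nine O–benzyl bonds are cut: in 8 the eight phenols are benzyl ethers, the acid is a benzyl ester and the two C3 hydroxyls are free. Benzyl is preferred to silyl or acyl groups because hydrogenolysis is neutral, whereas fluoride or base would meet free catechols and an epimerisable C2. The forward step must cleave aryl–OCH2Ph and ester C–O bonds only and leave the C4–C bonds and the cyclic C2–O1 ethers intact.

**8 ⇒ 5 + 7.** The bond from C4 of ring F to the CH2CO2Bn carbon is cut, giving the dimeric C4 ether 5 and the ketene silyl acetal 7 (from benzyl acetate 6). This bond is cut before the interflavan bond because 7 is far more nucleophilic than any arene carbon in the molecule. Its capture of the dimeric C4 cation therefore raises no regiochemical or chain-length question, and the harder interflavan bond can be made between unsubstituted partners. The forward reaction must deliver the carbon nucleophile to the β face of ring F; the α-disposed ring E and C3 hydroxyl ensure this from either C4 epimer of 5.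

**5 ⇒ 4.** The C4–O bond of ring F is removed, which leads to the octa-benzyl dimer 4 with a CH2 group at that position. The forward step is a C–H oxidation that must choose the C4–H2 of ring F over the C4–H of ring C and the two C2–H bonds. Making the lower unit with a leaving group already in place would give away the homo-coupling of the next cut.

**4 ⇒ 2 + 2 (key cut).** The C4(ring C)–C8(ring D) bond is cut. Because ring F of 4 is still unsubstituted, both halves are the same compound, tetra-O-benzyl ether 2. The precursor is half the size and has no C4 stereocentre. Forward, part of 2 is oxidised at C4 by a quinone hydride acceptor to the quinol ether 3, which alkylates C8 of the remaining 2. This requires β-face attack, C8 selectivity and a stop at the dimer. Against the established two-operation alternative (isolated C4 ether, then Lewis-acid coupling) it saves a step and an auxiliary alcohol.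

**2 ⇒ 1 and 7 ⇒ 6.** Phenol benzylation of 1 and O-silylation of the enolate of 6 are standard.

## Roads not taken

Alternative 1: the obvious cut breaks the interflavan bond last, between two different monomers. The lower unit is completed first as ester A1 (C4 oxidation of 2, capture by 7) and then serves as the C8 nucleophile toward a C4-activated upper unit, which needs a bromine cap on C8 (ether A2) if the partners are to be used one to one. The forward key step is Lewis-acid Friedel–Crafts alkylation of A1 by the cation from A2, followed by hydrogenolysis, which also removes the bromine. The chosen plan is better because its two coupling partners are the same compound: the excess of nucleophile that suppresses oligomers is simply unoxidised 2, which is recovered. In the obvious route that excess would be the three-step compound A1, or C8 must be capped and uncapped. With the cap it needs seven operations against six and isolates three C4-activated intermediates instead of one.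

Alternative 2: the same C4–C8 bond is made with reversed polarity. Bromide A3 (2 brominated at C8 and silylated at O3) is lithiated and added to the C4 ketone A4 of a second unit, and the tertiary carbinol A5 is deoxygenated by ionisation and hydride transfer. Regiochemistry at C8 would be certain, but the diaryl cation from A5 would take hydride on the β face, anti to the C2 aryl group and the C3 oxygen. That leaves the aryl group α (3,4-cis), the wrong configuration at C4 of ring C. The aryllithium also excludes an ester in the molecule, O3 must be protected and freed, and A4 lies two oxidation levels above the electrophile of the chosen plan, so at least four more operations are needed.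

Alternative 3: a dearomatisation introduces ring C flat, as the achiral flavylium salt A6, which C8 of 2 attacks at C4 to give the 4H-flavene A7; C2 and C3 are then set by reducing the enol ether double bond. The C–C bond should form easily, but C4 is created on a flat cation whose faces the remote stereocentres of 2 cannot distinguish. The C2=C3 bond of A7 would then have to accept both hydrogens on the face that carries the bulky C4 aryl group (to give 2,3-cis-3,4-trans), whereas hydrogenation from the open face is expected to give the all-cis isomer. Three stereocentres that 1 supplies or controls at no cost would have to be made against the intrinsic bias.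

Key step: step 2

Remark: α and β denote the faces of the pyran rings in the usual flavan convention (C2 aryl group α in the 2R series); equivalents given are planned amounts.

## Steps

Step 1
Reactants: 1 (−)-epicatechin
Product: 2 5,7,3′,4′-tetra-O-benzyl-(−)-epicatechin (2R,3R; C3 hydroxyl free)
Conditions: BnBr (4.4 equiv), K2CO3, DMF, 0 °C to rt, argon
Reagents that add atoms: benzyl bromide, BrCc1ccccc1
Why: Williamson etherification: K2CO3 deprotonates only the four phenols, so the secondary C3 alcohol stays free; low temperature and exclusion of air keep C2 from epimerising and the phenoxides from oxidising. No stereocentre is formed or touched.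

Step 2
Reactants: 2 5,7,3′,4′-tetra-O-benzyl-(−)-epicatechin (two molecules, one as hydride donor and one as arene nucleophile)
Product: 4 octa-O-benzylprocyanidin B2 [tetra-O-benzylepicatechin-(4β→8)-tetra-O-benzylepicatechin; upper unit (2R,3R,4R); lower unit (2R,3R)], via C4 quinol ether 3 (not isolated)
Conditions: DDQ (0.25 equiv), 4 Å MS, CH2Cl2, 0 °C to rt; then TMSOTf (5 mol %), −78 to −40 °C; Et3N
Reagents that add atoms: none
Why: Proposed new method: DDQ abstracts the pseudoaxial C4–Hβ of ring C as hydride and the resulting C4 cation (para to O7, ortho to O5 and O1) collapses with the hydroquinone anion to the quinol ether 3; as no alcohol is present, the only carbon nucleophile is C8 of the three-fold excess of unoxidised 2, and once the quinone is consumed catalytic TMSOTf re-ionises 3 so that Friedel–Crafts alkylation forms the C4–C8 bond irreversibly and releases the hydroquinone. The closest known reaction types are the DDQ-mediated C4 alkoxylation of this same ether (same cation, an alcohol as trap) and the Lewis-acid coupling of flavan C4 ethers with C8 of a second flavan unit; the step merges the two and turns the self-condensation that the alcohol normally suppresses into the productive path. No ring is closed. The single new stereocentre, C4 of ring C, is set as R (4β) by the substrate: the C2 aryl group and the C3 hydroxyl both shield the α face of the planar cation, so the arene adds to the β face, trans to the C3 hydroxyl and along the pseudoaxial trajectory, whichever C4 epimer of 3 ionises. Regioselectivity for C8 over C6 rests on C8 lying between the ring oxygen O1 and one benzyloxy group, whereas C6 is flanked by two benzyloxy groups. Chain length is held at two units because the quinone is the limiting reagent and is used up before the acid is added, so that 4 is formed only when no oxidant remains to take hydride from C4 of its lower unit, and because unoxidised 2, in excess, outcompetes C8 of 4 for the cation. The excess of 2 is recovered unchanged and is the only price of the selectivity.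

Step 3
Reactants: 4 octa-O-benzylprocyanidin B2
Product: 5 octa-O-benzyl-4β-(2-ethoxyethoxy)procyanidin B2 [ether on C4 of ring F; lower unit (2R,3R,4S)]
Conditions: DDQ (2 equiv), EtOCH2CH2OH (10 equiv), CH2Cl2, rt
Reagents that add atoms: 2-ethoxyethanol, CCOCCO
Why: DDQ-mediated benzylic C–H oxidation (oxidative alkoxylation): only the pseudoaxial C4–Hβ of ring F is aligned with the π system of a tri-oxygenated ring, whereas the C4–H of ring C is pseudoequatorial (in the nodal plane of ring A) and buried between two ortho-disubstituted arenes, so hydride should be taken from the lower unit alone. The alcohol traps the cation on the β face and the remaining pseudoequatorial C4–Hα resists a second abstraction; the configuration of this centre is erased again in step 5.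

Step 4
Reactants: 6 benzyl acetate
Product: 7 1-(benzyloxy)-1-(tert-butyldimethylsilyloxy)ethene (ketene silyl acetal)
Conditions: LiN(iPr)2, THF, −78 °C; TBSCl, DMPU, −78 °C to rt
Reagents that add atoms: tert-butyldimethylsilyl chloride, CC(C)(C)[Si](C)(C)Cl
Why: Kinetic deprotonation of the acetate and O-silylation of the lithium enolate (DMPU favours O- over C-silylation) give the ketene silyl acetal; no stereocentre is involved.

Step 5
Reactants: 5 octa-O-benzyl-4β-(2-ethoxyethoxy)procyanidin B2; 7 1-(benzyloxy)-1-(tert-butyldimethylsilyloxy)ethene (3 equiv)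
Product: 8 benzyl ester of octa-O-benzyl 9 [CH2CO2Bn on C4 of ring F; lower unit (2R,3R,4S); upper unit (2R,3R,4R)]
Conditions: TMSOTf (10 mol %), CH2Cl2, −78 °C; Et3N
Reagents that add atoms: none
Why: Mukaiyama-type SN1 alkylation: the silyl triflate ionises the C4 ether to the dimeric benzylic cation, which 7, far more nucleophilic than any arene carbon present, captures on the β face, anti to the α-disposed ring E and C3 hydroxyl, setting C4 of ring F as S (3,4-trans) from either epimer of 5. Silyl transfer to the departing alkoxide regenerates the silyl triflate, so the acid is catalytic and the interflavan bond never meets protic acid.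

Step 6
Reactants: 8 benzyl ester of octa-O-benzyl 9
Product: 9 (−)-epicatechin-(4β→8)-4β-carboxymethyl-(−)-epicatechin (target)
Conditions: H2 (1 atm), Pd(OH)2/C, THF–MeOH–H2O, rt
Reagents that add atoms: none
Why: Hydrogenolysis of eight aryl benzyl ethers and the benzyl ester under neutral conditions releases all phenols and the acid in one operation. The C4–C bonds, the cyclic C2–O1 ethers and all six stereocentres are untouched.

## Compound list

1 | (−)-epicatechin, (2R,3R)-2-(3,4-dihydroxyphenyl)chromane-3,5,7-triol | C1c2c(O)cc(O)cc2O[C@H](c2ccc(O)c(O)c2)[C@@H]1O | starting material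
2 | 5,7,3′,4′-tetra-O-benzyl-(−)-epicatechin (2R,3R) | C1c2c(OCc3ccccc3)cc(OCc3ccccc3)cc2O[C@H](c2ccc(OCc3ccccc3)c(OCc3ccccc3)c2)[C@@H]1O | intermediate
3 | 5,7,3′,4′-tetra-O-benzyl-4β-(2,3-dichloro-5,6-dicyano-4-hydroxyphenoxy)-(−)-epicatechin (C4 quinol ether, formed in the flask in step 2) | Oc1c(Cl)c(Cl)c(O[C@H]2c3c(OCc4ccccc4)cc(OCc4ccccc4)cc3O[C@H](c3ccc(OCc4ccccc4)c(OCc4ccccc4)c3)[C@@H]2O)c(C#N)c1C#N | intermediate
4 | octa-O-benzylprocyanidin B2, tetra-O-benzylepicatechin-(4β→8)-tetra-O-benzylepicatechin | C1c2c(OCc3ccccc3)cc(OCc3ccccc3)c([C@H]3c4c(OCc5ccccc5)cc(OCc5ccccc5)cc4O[C@H](c4ccc(OCc5ccccc5)c(OCc5ccccc5)c4)[C@@H]3O)c2O[C@H](c2ccc(OCc3ccccc3)c(OCc3ccccc3)c2)[C@@H]1O | intermediate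
5 | octa-O-benzylprocyanidin B2 carrying a 4β-(2-ethoxyethoxy) group on C4 of ring F | CCOCCO[C@H]1c2c(OCc3ccccc3)cc(OCc3ccccc3)c([C@H]3c4c(OCc5ccccc5)cc(OCc5ccccc5)cc4O[C@H](c4ccc(OCc5ccccc5)c(OCc5ccccc5)c4)[C@@H]3O)c2O[C@H](c2ccc(OCc3ccccc3)c(OCc3ccccc3)c2)[C@@H]1O | intermediate
6 | benzyl acetate | CC(=O)OCc1ccccc1 | starting material
7 | 1-(benzyloxy)-1-(tert-butyldimethylsilyloxy)ethene | C=C(OCc1ccccc1)O[Si](C)(C)C(C)(C)C | intermediate
8 | benzyl 2-[octa-O-benzyl-epicatechin-(4β→8)-epicatechin-4β-yl]acetate (nona-benzyl derivative of 9) | O=C(OCc1ccccc1)C[C@H]1c2c(OCc3ccccc3)cc(OCc3ccccc3)c([C@H]3c4c(OCc5ccccc5)cc(OCc5ccccc5)cc4O[C@H](c4ccc(OCc5ccccc5)c(OCc5ccccc5)c4)[C@@H]3O)c2O[C@H](c2ccc(OCc3ccccc3)c(OCc3ccccc3)c2)[C@@H]1O | intermediate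
9 | 2-[(2R,3R,4S)-2-(3,4-dihydroxyphenyl)-8-[(2R,3R,4R)-2-(3,4-dihydroxyphenyl)-3,5,7-trihydroxychroman-4-yl]-3,5,7-trihydroxychroman-4-yl]acetic acid | O=C(O)C[C@H]1c2c(O)cc(O)c([C@H]3c4c(O)cc(O)cc4O[C@H](c4ccc(O)c(O)c4)[C@@H]3O)c2O[C@H](c2ccc(O)c(O)c2)[C@@H]1O | target

## Step count and least certain steps

Total step count: 6. Longest linear sequence: 5 steps (1 → 2 → 4 → 5 → 8 → 9); step 4 is a one-step side branch.

**Step 2 (key step, proposed new method).** The likely failures are loss of control over the timing of ionisation and oxidation. If 3 ionises while quinone is still present, hydride abstraction from the lower unit of 4 would start chain growth to trimers. If acid meets residual quinone, single-electron oxidation of the electron-rich rings would give oxidative biaryl coupling. Partial attack through C6 is a smaller risk. Fallback (known chemistry): setting out from 2, DDQ oxidation in the presence of 2-ethoxyethanol gives the monomeric 4β-(2-ethoxyethoxy) ether F1. F1 is then ionised with catalytic TMSOTf at −78 °C in the presence of a several-fold excess of 2, the established Lewis-acid interflavan coupling, and the route is rejoined at 4.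

**Step 3.** The risk is hydride abstraction at the wrong benzylic site (C4–H of ring C or a C2–H), a second oxidation at C4 of ring F, or capture of the dimeric cation by C8 of another dimer instead of the alcohol. These would arise because 4 offers four benzylic positions and two free arene carbons to a strong oxidant. Fallback: the leaving group for the second C–C bond is installed before the interflavan bond is made (orthogonal hard/soft activation). Setting out from 2, the monomeric ether F1 (made as in the fallback for step 2) is converted with 2,6-dimethylbenzenethiol and BF3·OEt2 into the 4β-aryl sulfide F2. F2, inert to silyl triflate and used in excess, acts as C8 nucleophile toward F1 (TMSOTf, −78 °C) to give the dimeric sulfide F3. Thiophilic activation of F3 with AgOTf in the presence of 7 delivers 8, where the route is rejoined.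

**Step 5.** The risk is silyl transfer from 7 to the two free C3 hydroxyls and to liberated alcohol, with protonolysis of the nucleophile outrunning C–C bond formation; the starved cation would then alkylate C8 of another molecule. Fallback: setting out from 5, capture of the cation with allyltrimethylsilane (TMSOTf, −78 °C), which is insensitive to protic groups, gives the 4β-allyl compound F4. Oxidative cleavage (OsO4 catalytic, NaIO4, 2,6-lutidine) gives aldehyde F5, and NaClO2 oxidation (NaH2PO4, 2-methyl-2-butene) gives acid F6. Hydrogenolysis of F6 under the conditions of step 6 rejoins the route at 9.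

## Further compounds

F1 | step 2 | 5,7,3′,4′-tetra-O-benzyl-4β-(2-ethoxyethoxy)-(−)-epicatechin (2R,3R,4S) | CCOCCO[C@H]1c2c(OCc3ccccc3)cc(OCc3ccccc3)cc2O[C@H](c2ccc(OCc3ccccc3)c(OCc3ccccc3)c2)[C@@H]1O
F2 | step 3 | 5,7,3′,4′-tetra-O-benzyl-4β-(2,6-dimethylphenylthio)-(−)-epicatechin (2R,3S,4S) | Cc1cccc(C)c1S[C@H]1c2c(OCc3ccccc3)cc(OCc3ccccc3)cc2O[C@H](c2ccc(OCc3ccccc3)c(OCc3ccccc3)c2)[C@@H]1O
F3 | step 3 | octa-O-benzylprocyanidin B2 carrying a 4β-(2,6-dimethylphenylthio) group on C4 of ring F | Cc1cccc(C)c1S[C@H]1c2c(OCc3ccccc3)cc(OCc3ccccc3)c([C@H]3c4c(OCc5ccccc5)cc(OCc5ccccc5)cc4O[C@H](c4ccc(OCc5ccccc5)c(OCc5ccccc5)c4)[C@@H]3O)c2O[C@H](c2ccc(OCc3ccccc3)c(OCc3ccccc3)c2)[C@@H]1O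
F4 | step 5 | octa-O-benzylprocyanidin B2 carrying a 4β-allyl group on C4 of ring F | C=CC[C@H]1c2c(OCc3ccccc3)cc(OCc3ccccc3)c([C@H]3c4c(OCc5ccccc5)cc(OCc5ccccc5)cc4O[C@H](c4ccc(OCc5ccccc5)c(OCc5ccccc5)c4)[C@@H]3O)c2O[C@H](c2ccc(OCc3ccccc3)c(OCc3ccccc3)c2)[C@@H]1O
F5 | step 5 | octa-O-benzylprocyanidin B2 carrying a 4β-(2-oxoethyl) group on C4 of ring F (aldehyde) | O=CC[C@H]1c2c(OCc3ccccc3)cc(OCc3ccccc3)c([C@H]3c4c(OCc5ccccc5)cc(OCc5ccccc5)cc4O[C@H](c4ccc(OCc5ccccc5)c(OCc5ccccc5)c4)[C@@H]3O)c2O[C@H](c2ccc(OCc3ccccc3)c(OCc3ccccc3)c2)[C@@H]1O
F6 | step 5 | octa-O-benzyl ether of 9 (free carboxylic acid) | O=C(O)C[C@H]1c2c(OCc3ccccc3)cc(OCc3ccccc3)c([C@H]3c4c(OCc5ccccc5)cc(OCc5ccccc5)cc4O[C@H](c4ccc(OCc5ccccc5)c(OCc5ccccc5)c4)[C@@H]3O)c2O[C@H](c2ccc(OCc3ccccc3)c(OCc3ccccc3)c2)[C@@H]1O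
A1 | alternative 1 | benzyl 2-[5,7,3′,4′-tetra-O-benzyl-(−)-epicatechin-4β-yl]acetate (2R,3R,4S) | O=C(OCc1ccccc1)C[C@H]1c2c(OCc3ccccc3)cc(OCc3ccccc3)cc2O[C@H](c2ccc(OCc3ccccc3)c(OCc3ccccc3)c2)[C@@H]1O
A2 | alternative 1 | 5,7,3′,4′-tetra-O-benzyl-8-bromo-4β-(2-ethoxyethoxy)-(−)-epicatechin | CCOCCO[C@H]1c2c(OCc3ccccc3)cc(OCc3ccccc3)c(Br)c2O[C@H](c2ccc(OCc3ccccc3)c(OCc3ccccc3)c2)[C@@H]1O
A3 | alternative 2 | 5,7,3′,4′-tetra-O-benzyl-8-bromo-3-O-(tert-butyldimethylsilyl)-(−)-epicatechin | C1c2c(OCc3ccccc3)cc(OCc3ccccc3)c(Br)c2O[C@H](c2ccc(OCc3ccccc3)c(OCc3ccccc3)c2)[C@@H]1O[Si](C)(C)C(C)(C)C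
A4 | alternative 2 | 5,7,3′,4′-tetra-O-benzyl-3-O-(tert-butyldimethylsilyl)-4-oxo-(−)-epicatechin (2,3-cis) | O=C1c2c(OCc3ccccc3)cc(OCc3ccccc3)cc2O[C@H](c2ccc(OCc3ccccc3)c(OCc3ccccc3)c2)[C@@H]1O[Si](C)(C)C(C)(C)C
A5 | alternative 2 | tertiary carbinol from addition of lithiated A3 to A4 (4β-aryl, 4α-hydroxy on ring C; both O3 silylated) | C1c2c(OCc3ccccc3)cc(OCc3ccccc3)c([C@@]3(O)c4c(OCc5ccccc5)cc(OCc5ccccc5)cc4O[C@H](c4ccc(OCc5ccccc5)c(OCc5ccccc5)c4)[C@@H]3O[Si](C)(C)C(C)(C)C)c2O[C@H](c2ccc(OCc3ccccc3)c(OCc3ccccc3)c2)[C@@H]1O[Si](C)(C)C(C)(C)C
A6 | alternative 3 | 3,5,7,3′,4′-penta-O-benzylcyanidin (flavylium) triflate | c1c(OCc2ccccc2)c(-c2ccc(OCc3ccccc3)c(OCc3ccccc3)c2)[o+]c2cc(OCc3ccccc3)cc(OCc3ccccc3)c12.[O-]S(=O)(=O)C(F)(F)F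
A7 | alternative 3 | 4-(tetra-O-benzylepicatechin-8-yl)-3,5,7,3′,4′-penta-O-benzyl-4H-flav-2-ene (both C4 epimers of the flavene) | C1c2c(OCc3ccccc3)cc(OCc3ccccc3)c(C3C(OCc4ccccc4)=C(c4ccc(OCc5ccccc5)c(OCc5ccccc5)c4)Oc4cc(OCc5ccccc5)cc(OCc5ccccc5)c34)c2O[C@H](c2ccc(OCc3ccccc3)c(OCc3ccccc3)c2)[C@@H]1O
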